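**Plan**

- Retrosynthesis: after removal of six benzyl ethers, each of the two identical terminal rings (a 2-butanoyl-4,4-dimethylcyclohexane-1,3,5-trione whose C6 carries the CH2–aryl link) is cut at C1–C2 and at C4–C5. This leaves a bis(malonyl) core (C1, C6, C5 of each ring) and two C3 units (C2, C3, C4 with the butanoyl group).
- Enabling feature: around each terminal ring three carbonyl-level carbons (C1, C3, C5) alternate with three enolate-level carbons (C2, C4, C6). The ring is therefore the [3+3] union of a malonyl 1,3-dielectrophile with a 1,3-dinucleophilic β-diketone unit, and the twofold symmetry of the tetramer lets both rings form in one three-component operation.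
- The dinucleophile is the 1-amino-3-silyloxy diene 6: the butanoyl carbonyl is masked as a pyrrolidine enaminone so that only the isopropyl methine can be enolised, and the mask leaves in the acidic work-up of the key step.
- Forward: the aromatic rings come from phloroglucinol (acylation, formaldehyde bridging); formylation, benzylation, reductive alkylation of Meldrum's acid and hydrolysis give the bis(malonic acid); the two terminal carbocycles are closed last, then hydrogenolysis.
- Stereochemistry: the target is achiral, with no stereocentre and no stereogenic double bond, so nothing has to be controlled.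

Key step: step 10

Assumption: the enolised β-triketone rings interconvert freely between tautomers, so the tautomer drawn and those formed in the flask are taken as one compound.

**Route**

Step 1
Reactants: 1 pent-1-yne; 2 2-methylpropanoyl chloride
Product: 3 2-methyloct-4-yn-3-one
Conditions: PdCl2(PPh3)2 (2 mol%), CuI (4 mol%), Et3N, THF, rt
Reagents that add atoms: none
Why: Acyl Sonogashira coupling of a terminal alkyne with an aliphatic acid chloride should give the ynone directly.

Step 2
Reactants: 3 2-methyloct-4-yn-3-one; 4 pyrrolidine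
Product: 5 (4E)-2-methyl-5-(pyrrolidin-1-yl)oct-4-en-3-one
Conditions: EtOH, 0 °C → rt
Reagents that add atoms: none
Why: Conjugate (aza-Michael) addition of a secondary amine to an ynone places nitrogen only on the former alkyne β-carbon, so the future butanoyl carbonyl is masked regiospecifically as the (E)-enaminone.

Step 3
Reactants: 5 (4E)-2-methyl-5-(pyrrolidin-1-yl)oct-4-en-3-one
Product: 6 1-[(4E)-2-methyl-3-(trimethylsilyloxy)octa-2,4-dien-5-yl]pyrrolidine
Conditions: LDA (LiN(iPr)2), THF, −78 °C; Me3SiCl, −78 °C → rt; pentane, filtration, used crude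
Reagents that add atoms: chlorotrimethylsilane, C[Si](C)(C)Cl
Why: Kinetic α'-deprotonation of a vinylogous amide should give the cross-conjugated enolate at the isopropyl methine, and O-silylation traps it as the 1-amino-3-silyloxy diene (standard enolate silylation).

Step 4
Reactants: 7 phloroglucinol (benzene-1,3,5-triol); 8 butanoyl chloride
Product: 9 1-(2,4,6-trihydroxyphenyl)butan-1-one
Conditions: AlCl3, PhNO2/CH2Cl2, 0 → 40 °C; ice/aq. HCl
Reagents that add atoms: none
Why: Friedel–Crafts acylation of phloroglucinol should stop after one acyl group because the product ketone is deactivated as its AlCl3 chelate.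

Step 5
Reactants: 9 1-(2,4,6-trihydroxyphenyl)butan-1-one (two molecules)
Product: 10 1,1'-[methylenebis(2,4,6-trihydroxybenzene-3,1-diyl)]di(butan-1-one)
Conditions: 37% aq. CH2O (0.4 equiv per 9), 1% aq. KOH, 0 °C → rt; dil. HCl
Reagents that add atoms: formaldehyde, C=O
Why: Hydroxymethylation of the phenoxide, loss of water to an ortho-quinone methide and conjugate addition of a second ring is the classical formaldehyde methylene-bridging of acylphloroglucinols, and the excess of 9 should suppress oligomers.

Step 6
Reactants: 10 1,1'-[methylenebis(2,4,6-trihydroxybenzene-3,1-diyl)]di(butan-1-one)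
Product: 11 3,3'-methylenebis(5-butanoyl-2,4,6-trihydroxybenzaldehyde)
Conditions: POCl3, DMF, EtOAc, 0 °C → rt; H2O, 50 °C
Reagents that add atoms: N,N-dimethylformamide, CN(C)C=O; water, O
Why: Vilsmeier–Haack formylation should attack the only unsubstituted, doubly oxygen-activated carbon of each ring, and hydrolysis of the iminium salt gives the aldehyde.

Step 7
Reactants: 11 3,3'-methylenebis(5-butanoyl-2,4,6-trihydroxybenzaldehyde)
Product: 12 3,3'-methylenebis[2,4,6-tris(benzyloxy)-5-butanoylbenzaldehyde]
Conditions: BnBr, K2CO3, n-Bu4NI (cat.), DMF, 60 °C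
Reagents that add atoms: benzyl bromide, BrCc1ccccc1
Why: Williamson etherification; every ring carbon is substituted, so O-alkylation is the only aromatic outcome, and heating in DMF should overcome the hydrogen bonding of the hydroxyls to the neighbouring carbonyls.

Step 8
Reactants: 12 3,3'-methylenebis[2,4,6-tris(benzyloxy)-5-butanoylbenzaldehyde]; 13 Meldrum's acid (2,2-dimethyl-1,3-dioxane-4,6-dione, two molecules)
Product: 15 5,5'-{methylenebis[(2,4,6-tris(benzyloxy)-5-butanoylbenzene-3,1-diyl)methylene]}bis(2,2-dimethyl-1,3-dioxane-4,6-dione), via bis(arylidene Meldrum's acid) 14 (not isolated)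
Conditions: Hantzsch ester (diethyl 2,6-dimethyl-1,4-dihydropyridine-3,5-dicarboxylate), L-proline (20 mol%), EtOH/CH2Cl2, rt
Reagents that add atoms: none
Why: Three-component reductive alkylation: Knoevenagel condensation gives the arylidene Meldrum's acid, which should be reduced in the flask by hydride transfer from the Hantzsch ester while ketones and benzyl ethers stay untouched.

Step 9
Reactants: 15 bis(arylmethyl Meldrum's acid) from step 8
Product: 16 2,2'-{methylenebis[(2,4,6-tris(benzyloxy)-5-butanoylbenzene-3,1-diyl)methylene]}dipropanedioic acid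
Conditions: 2 M aq. HCl, THF, 50 °C
Reagents that add atoms: water, O
Why: Acid-catalysed hydrolysis of the cyclic isopropylidene acylal should release acetone and the substituted malonic acid below its decarboxylation temperature, and benzyl aryl ethers are stable to dilute acid.

Step 10
Reactants: 16 bis(malonic acid) from step 9; 6 1-[(4E)-2-methyl-3-(trimethylsilyloxy)octa-2,4-dien-5-yl]pyrrolidine (two molecules)
Product: 19 6,6'-{methylenebis[(2,4,6-tris(benzyloxy)-5-butanoylbenzene-3,1-diyl)methylene]}bis(2-butanoyl-3,5-dihydroxy-4,4-dimethylcyclohexa-2,5-dien-1-one), via tetra(acyl chloride) 17 (not isolated), via bis(pyrrolidinylbutylidene) bis-trione 18 (not isolated)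
Conditions: (COCl)2, DMF (cat.), CH2Cl2, 0 °C → rt, evaporate; 6 (2.4 equiv), CH2Cl2 (0.01 M), −78 → 0 °C; 2,6-lutidine, 0 °C → rt; 1 M aq. HCl/THF, rt → 40 °C
Reagents that add atoms: water, O
Why: Proposed new method: the silyl enol ether terminus (CMe2) of the 1-amino-3-silyloxy diene 6 should add to one acyl chloride of each malonyl unit of 17 with loss of Me3SiCl (Mukaiyama-type C-acylation, making the quaternary C4 and the C4–C5 bond), and the enaminone so regenerated should then be C-acylated at its α-carbon by the second acyl chloride, directly or through the acylketene that 2,6-lutidine forms by loss of HCl, closing the ring through the C1–C2 bond to give 18, whose vinylogous amide is hydrolysed by the aqueous acid to the butanoyl ketone of 19. The closest known reaction types are the [3+3] cyclisation of 1,3-bis(silyloxy)-1,3-dienes with 1,3-dielectrophiles, the double Claisen condensation of acetonedicarboxylates with malonates to phloroglucinols, and the C-acylation of enaminones by acid chlorides followed by hydrolysis to 2-acyl-1,3-diones; none has been shown for an aminosilyloxy diene with a malonyl dichloride. Each of the two cyclohexane-1,3,5-trione rings closes by a 6-(enolexo)-exo-trig acylation, and since the CMe2 carbon and the enaminone α-carbon are the only two nucleophilic carbons of 6, either order of the two acylations leads to the same ring. No stereocentre is formed. The step needs regioselectivity between the gem-dimethyl carbon and the butanoyl α-carbon, secured because the butanoyl carbonyl is an enaminone carbon that cannot enolise towards the propyl chain under these non-basic conditions, and C- over O-acylation, secured because O-acyl isomers (enol esters, acyloxy-iminium species) remain acyl donors and revert while the C,C-diacylated vinylogous amide is the thermodynamic sink. High dilution and the gem-dimethyl effect should favour the intramolecular six-ring closure over oligomerisation across the two malonyl units.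

Step 11
Reactants: 19 hexa-O-benzyl ether from step 10
Product: 20 6,6'-{methylenebis[(5-butanoyl-2,4,6-trihydroxybenzene-3,1-diyl)methylene]}bis(2-butanoyl-3,5-dihydroxy-4,4-dimethylcyclohexa-2,5-dien-1-one) (CNP0110234.0)
Conditions: H2 (1 atm), Pd/C (10 wt% palladium on carbon), EtOAc/MeOH, rt
Reagents that add atoms: none
Why: Catalytic hydrogenolysis of benzyl aryl ethers should free the six phenols, while the tetrasubstituted enol double bonds of the vinylogous-acid rings and the hydrogen-bonded aryl ketones should not be reduced at 1 atm and room temperature.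

**Compound list**

1 | pent-1-yne | CCCC#C | starting material
2 | 2-methylpropanoyl chloride | CC(C)C(=O)Cl | starting material
3 | 2-methyloct-4-yn-3-one | CCCC#CC(=O)C(C)C | intermediate
4 | pyrrolidine | C1CCNC1 | starting material
5 | (4E)-2-methyl-5-(pyrrolidin-1-yl)oct-4-en-3-one | CCC/C(N1CCCC1)=C\C(=O)C(C)C | intermediate
6 | 1-[(4E)-2-methyl-3-(trimethylsilyloxy)octa-2,4-dien-5-yl]pyrrolidine | CCC/C(N1CCCC1)=C\C(O[Si](C)(C)C)=C(C)C | intermediate
7 | phloroglucinol (benzene-1,3,5-triol) | Oc1cc(O)cc(O)c1 | starting material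
8 | butanoyl chloride | CCCC(=O)Cl | starting material
9 | 1-(2,4,6-trihydroxyphenyl)butan-1-one | CCCC(=O)c1c(O)cc(O)cc1O | intermediate
10 | 1,1'-[methylenebis(2,4,6-trihydroxybenzene-3,1-diyl)]di(butan-1-one) | CCCC(=O)c1c(O)cc(O)c(Cc2c(O)cc(O)c(C(=O)CCC)c2O)c1O | intermediate
11 | 3,3'-methylenebis(5-butanoyl-2,4,6-trihydroxybenzaldehyde) | CCCC(=O)c1c(O)c(C=O)c(O)c(Cc2c(O)c(C=O)c(O)c(C(=O)CCC)c2O)c1O | intermediate
12 | 3,3'-methylenebis[2,4,6-tris(benzyloxy)-5-butanoylbenzaldehyde] | CCCC(=O)c1c(OCc2ccccc2)c(C=O)c(OCc2ccccc2)c(Cc2c(OCc3ccccc3)c(C=O)c(OCc3ccccc3)c(C(=O)CCC)c2OCc2ccccc2)c1OCc1ccccc1 | intermediate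
13 | Meldrum's acid (2,2-dimethyl-1,3-dioxane-4,6-dione) | CC1(C)OC(=O)CC(=O)O1 | starting material
14 | 5,5'-{methylenebis[(2,4,6-tris(benzyloxy)-5-butanoylbenzene-3,1-diyl)methanylylidene]}bis(2,2-dimethyl-1,3-dioxane-4,6-dione) | CCCC(=O)c1c(OCc2ccccc2)c(C=C2C(=O)OC(C)(C)OC2=O)c(OCc2ccccc2)c(Cc2c(OCc3ccccc3)c(C=C3C(=O)OC(C)(C)OC3=O)c(OCc3ccccc3)c(C(=O)CCC)c2OCc2ccccc2)c1OCc1ccccc1 | intermediate
15 | 5,5'-{methylenebis[(2,4,6-tris(benzyloxy)-5-butanoylbenzene-3,1-diyl)methylene]}bis(2,2-dimethyl-1,3-dioxane-4,6-dione) | CCCC(=O)c1c(OCc2ccccc2)c(CC2C(=O)OC(C)(C)OC2=O)c(OCc2ccccc2)c(Cc2c(OCc3ccccc3)c(CC3C(=O)OC(C)(C)OC3=O)c(OCc3ccccc3)c(C(=O)CCC)c2OCc2ccccc2)c1OCc1ccccc1 | intermediate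
16 | 2,2'-{methylenebis[(2,4,6-tris(benzyloxy)-5-butanoylbenzene-3,1-diyl)methylene]}dipropanedioic acid | CCCC(=O)c1c(OCc2ccccc2)c(CC(C(=O)O)C(=O)O)c(OCc2ccccc2)c(Cc2c(OCc3ccccc3)c(CC(C(=O)O)C(=O)O)c(OCc3ccccc3)c(C(=O)CCC)c2OCc2ccccc2)c1OCc1ccccc1 | intermediate
17 | 2,2'-{methylenebis[(2,4,6-tris(benzyloxy)-5-butanoylbenzene-3,1-diyl)methylene]}dipropanedioyl tetrachloride | CCCC(=O)c1c(OCc2ccccc2)c(CC(C(=O)Cl)C(=O)Cl)c(OCc2ccccc2)c(Cc2c(OCc3ccccc3)c(CC(C(=O)Cl)C(=O)Cl)c(OCc3ccccc3)c(C(=O)CCC)c2OCc2ccccc2)c1OCc1ccccc1 | intermediate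
18 | 4,4'-{methylenebis[(2,4,6-tris(benzyloxy)-5-butanoylbenzene-3,1-diyl)methylene]}bis{5-hydroxy-6,6-dimethyl-2-[1-(pyrrolidin-1-yl)butylidene]cyclohex-4-ene-1,3-dione} | CCCC(=O)c1c(OCc2ccccc2)c(CC2=C(O)C(C)(C)C(=O)C(=C(CCC)N3CCCC3)C2=O)c(OCc2ccccc2)c(Cc2c(OCc3ccccc3)c(CC3=C(O)C(C)(C)C(=O)C(=C(CCC)N4CCCC4)C3=O)c(OCc3ccccc3)c(C(=O)CCC)c2OCc2ccccc2)c1OCc1ccccc1 | intermediate
19 | 6,6'-{methylenebis[(2,4,6-tris(benzyloxy)-5-butanoylbenzene-3,1-diyl)methylene]}bis(2-butanoyl-3,5-dihydroxy-4,4-dimethylcyclohexa-2,5-dien-1-one) | CCCC(=O)c1c(OCc2ccccc2)c(CC2=C(O)C(C)(C)C(O)=C(C(=O)CCC)C2=O)c(OCc2ccccc2)c(Cc2c(OCc3ccccc3)c(CC3=C(O)C(C)(C)C(O)=C(C(=O)CCC)C3=O)c(OCc3ccccc3)c(C(=O)CCC)c2OCc2ccccc2)c1OCc1ccccc1 | intermediate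
20 | 6,6'-{methylenebis[(5-butanoyl-2,4,6-trihydroxybenzene-3,1-diyl)methylene]}bis(2-butanoyl-3,5-dihydroxy-4,4-dimethylcyclohexa-2,5-dien-1-one), CNP0110234.0 | CCCC(=O)C1=C(O)C(C)(C)C(O)=C(Cc2c(O)c(Cc3c(O)c(CC4=C(O)C(C)(C)C(O)=C(C(=O)CCC)C4=O)c(O)c(C(=O)CCC)c3O)c(O)c(C(=O)CCC)c2O)C1=O | target

**Totals and risks**

Total step count: 11. Longest linear sequence: 8 steps (steps 4 to 11, from phloroglucinol); the three-step side branch (steps 1 to 3) joins at step 10.

Steps most likely to fail:

1. Step 10 (Proposed new method). What may go wrong: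
   - O-acylation instead of C-acylation at either stage;
   - intermolecular second acylation leading to oligomers;
   - ketene dimerisation;
   - lactonisation of an ortho benzyl ether onto an acyl chloride with loss of the benzyl group;
   - incomplete hydrolysis of the vinylogous amide.

   Fallback with known chemistry: the convergent phloroglucinol route. It sets out from 9 and also uses 10 from step 5. Exhaustive C-methylation of 9 at one ring carbon (MeI, NaOMe, MeOH, 0 °C → rt) should give 2-butanoyl-3,5-dihydroxy-4,4-dimethylcyclohexa-2,5-dien-1-one (butanoylfilicinic acid) F1. Treating F1 (2 equiv), 10 and formaldehyde (2 equiv) in 1% aq. KOH at 0 °C → rt should then bridge the free ring carbon of each filicinic acid ring to the free aromatic carbon of each ring of 10 (the same ortho-quinone methide chemistry as in step 5). The fallback comes back to the route at 20 without any protecting group.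

2. Step 3. What may go wrong: poor site selectivity of deprotonation between the isopropyl methine and the γ-methylene of the propyl chain, and hydrolytic loss of the silyl group on handling.

   Fallback: generate the enol silane by 1,4-hydrosilylation instead of deprotonation. It sets out from 1. Acyl Sonogashira coupling of 1 with methacryloyl chloride (PdCl2(PPh3)2, CuI, Et3N, THF) should give 2-methyloct-1-en-4-yn-3-one F2. Conjugate addition of 4 to the ynone (EtOH, −20 °C) should give (4E)-2-methyl-5-(pyrrolidin-1-yl)octa-1,4-dien-3-one F3. RhCl(PPh3)3-catalysed 1,4-hydrosilylation of the isopropenyl ketone with Et3SiH delivers hydrogen to the terminal CH2 and silicon to oxygen and should give 1-[(4E)-2-methyl-3-(triethylsilyloxy)octa-2,4-dien-5-yl]pyrrolidine F4, the triethylsilyl analogue of 6 with the enol ether fixed at the gem-dimethyl carbon. F4 takes the place of 6 in step 10 and the route comes back at 19.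

3. Step 9. What may go wrong: decarboxylation of the monosubstituted malonic acids during the acidic hydrolysis, or sluggish ring opening of the very lipophilic substrate.

   Fallback: carry the malonyl unit as a dimethyl ester and open it with base at room temperature. It sets out from 12. Knoevenagel condensation with dimethyl malonate (piperidine, AcOH, toluene, reflux, water separator) should give tetramethyl 2,2'-{methylenebis[(2,4,6-tris(benzyloxy)-5-butanoylbenzene-3,1-diyl)methanylylidene]}dipropanedioate F5. Conjugate reduction (NaBH4, THF/MeOH, 0 °C) should give tetramethyl 2,2'-{methylenebis[(2,4,6-tris(benzyloxy)-5-butanoylbenzene-3,1-diyl)methylene]}dipropanedioate F6. Saponification (LiOH, THF/H2O, rt; cold acidification) comes back to the route at 16.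

**Further compounds**

F1 | step 10 | 2-butanoyl-3,5-dihydroxy-4,4-dimethylcyclohexa-2,5-dien-1-one (butanoylfilicinic acid) | CCCC(=O)C1=C(O)C(C)(C)C(O)=CC1=O
F2 | step 3 | 2-methyloct-1-en-4-yn-3-one | CCCC#CC(=O)C(C)=C
F3 | step 3 | (4E)-2-methyl-5-(pyrrolidin-1-yl)octa-1,4-dien-3-one | CCC/C(N1CCCC1)=C\C(=O)C(C)=C
F4 | step 3 | 1-[(4E)-2-methyl-3-(triethylsilyloxy)octa-2,4-dien-5-yl]pyrrolidine | CCC/C(N1CCCC1)=C\C(O[Si](CC)(CC)CC)=C(C)C
F5 | step 9 | tetramethyl 2,2'-{methylenebis[(2,4,6-tris(benzyloxy)-5-butanoylbenzene-3,1-diyl)methanylylidene]}dipropanedioate | CCCC(=O)c1c(OCc2ccccc2)c(C=C(C(=O)OC)C(=O)OC)c(OCc2ccccc2)c(Cc2c(OCc3ccccc3)c(C=C(C(=O)OC)C(=O)OC)c(OCc3ccccc3)c(C(=O)CCC)c2OCc2ccccc2)c1OCc1ccccc1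
F6 | step 9 | tetramethyl 2,2'-{methylenebis[(2,4,6-tris(benzyloxy)-5-butanoylbenzene-3,1-diyl)methylene]}dipropanedioate | CCCC(=O)c1c(OCc2ccccc2)c(CC(C(=O)OC)C(=O)OC)c(OCc2ccccc2)c(Cc2c(OCc3ccccc3)c(CC(C(=O)OC)C(=O)OC)c(OCc3ccccc3)c(C(=O)CCC)c2OCc2ccccc2)c1OCc1ccccc1
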